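Labels: C7 is the carbinol carbon, C8 and C9 the ring CH and OCH2 next to it, C7' the benzylic CH2, C8' and C9' the ring CH and OCH2 on that side. Backwards, the two phenol benzyl ethers come off, the ring bond O–C9 is cut (the oxygen then sits on C9' of a lactone closed onto O7), then C8'–C9' (carbon monoxide), C7'–aryl (Heck) and C7–C8 (allylboration).
Enabling feature: C9' is a single carbon on C8' lying 1,4 to the C7 oxygen, so a formyl group delivered to C8' of a C7'=C8' styrene under direction of the C7 hydroxyl closes at once to the five-membered lactol O7–C7–C8–C8'–C9'.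
Forward order: (Z)-allylboronate, syn homoallylic alcohol, Heck arylation, hydroformylation to the lactol (first ring), oxidation to the lactone, then hydride opening of that ring and 5-exo-tet closure of the C9' oxygen onto C9 to give the tetrahydrofuran (O, C9, C8, C8', C9').
Stereochemistry: C7 and C8 come from a chiral phosphoric acid-catalysed allylboration with a (Z)-boronate; C8' is set by C8 in the chelated hydroformylation (trans on the lactol, which is cis on the final tetrahydrofuran).

Key step: step 6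

Assumption: 3-(benzyloxy)-4-methoxybenzaldehyde is bought (it is one benzylation from isovanillin), and (S)-TRIP is taken to direct allyl transfer to the Si face of the aldehyde, the mirror image of the Re-face attack known for the (R)-acid.

Step 1
Reactants: 1 tert-butyldimethyl(prop-2-yn-1-yloxy)silane
Product: 2 (Z)-tert-butyldimethyl{[3-(4,4,5,5-tetramethyl-1,3,2-dioxaborolan-2-yl)prop-2-en-1-yl]oxy}silane
Conditions: pinacolborane, [Rh(cod)Cl]2 (1.5 mol%), P(i-Pr)3 (6 mol%), Et3N, cyclohexane, rt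
Reagents that add atoms: pinacolborane, CC1(C)OBOC1(C)C
Why: Rhodium-catalysed trans-hydroboration of a terminal alkyne, which runs through a rhodium vinylidene and so puts boron on the terminal carbon cis to the CH2OTBS group, should give the (Z)-alkenylboronate.

Step 2
Reactants: 2 (Z)-tert-butyldimethyl{[3-(4,4,5,5-tetramethyl-1,3,2-dioxaborolan-2-yl)prop-2-en-1-yl]oxy}silane
Product: 4 (Z)-tert-butyldimethyl{[4-(4,4,5,5-tetramethyl-1,3,2-dioxaborolan-2-yl)but-2-en-1-yl]oxy}silane, via chloromethyl borate complex 3 (not isolated)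
Conditions: BrCH2Cl, n-BuLi, THF, −78 °C to rt
Reagents that add atoms: bromochloromethane, ClCBr
Why: Matteson homologation, in which chloromethyllithium formed in situ adds to boron and the alkenyl group shifts from boron to carbon with loss of chloride, should keep the Z geometry and turn the alkenylboronate into the allylboronate.

Step 3
Reactants: 4 (Z)-tert-butyldimethyl{[4-(4,4,5,5-tetramethyl-1,3,2-dioxaborolan-2-yl)but-2-en-1-yl]oxy}silane; 5 3-(benzyloxy)-4-methoxybenzaldehyde
Product: 7 (1S,2S)-1-[3-(benzyloxy)-4-methoxyphenyl]-2-{[(tert-butyldimethylsilyl)oxy]methyl}but-3-en-1-ol, via pinacol borate ester 6 (not isolated)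
Conditions: (S)-TRIP (5 mol%), toluene, −30 °C; aqueous NaHCO3 work-up
Reagents that add atoms: none
Why: Chiral phosphoric acid-catalysed allylboration through a closed chair transition state, in which the Z geometry of 4 places the C7 hydroxyl and the C9 arm syn and (S)-TRIP, bound to a boronate oxygen and the formyl hydrogen, should direct attack to the Si face of the aldehyde, so that C7 and C8 are both set as S.

Step 4
Reactants: 8 5-bromo-2-methoxyphenol
Product: 9 2-(benzyloxy)-4-bromo-1-methoxybenzene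
Conditions: BnBr, K2CO3, DMF, rt
Reagents that add atoms: benzyl bromide, BrCc1ccccc1
Why: Williamson ether synthesis of a phenoxide with a benzylic bromide under mild carbonate base.

Step 5
Reactants: 7 (1S,2S)-1-[3-(benzyloxy)-4-methoxyphenyl]-2-{[(tert-butyldimethylsilyl)oxy]methyl}but-3-en-1-ol; 9 2-(benzyloxy)-4-bromo-1-methoxybenzene
Product: 10 (1S,2S,3E)-1,4-bis[3-(benzyloxy)-4-methoxyphenyl]-2-{[(tert-butyldimethylsilyl)oxy]methyl}but-3-en-1-ol
Conditions: Pd(OAc)2 (5 mol%), P(o-tol)3 (10 mol%), Et3N, DMF, 90 °C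
Reagents that add atoms: none
Why: Mizoroki–Heck reaction, in which the arylpalladium bromide adds to the vinyl group with the aryl on the unhindered terminal carbon and syn β-hydride elimination toward the new benzylic position should give the conjugated E-styrene without touching C7 or C8.

Step 6
Reactants: 10 (1S,2S,3E)-1,4-bis[3-(benzyloxy)-4-methoxyphenyl]-2-{[(tert-butyldimethylsilyl)oxy]methyl}but-3-en-1-ol; 11 carbon monoxide
Product: 13 (3R,4S,5S)-3-[3-(benzyloxy)-4-methoxybenzyl]-5-[3-(benzyloxy)-4-methoxyphenyl]-4-{[(tert-butyldimethylsilyl)oxy]methyl}tetrahydrofuran-2-ol (both anomers), via hydroxy aldehyde 12 (not isolated)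
Conditions: Rh(acac)(CO)2 (2 mol%), Ph2POCH3 (20 mol%), CO/H2 (1:1, 40 bar), 4 Å MS, THF, 50 °C
Reagents that add atoms: carbon monoxide (compound 11), [C-]#[O+]
Why: The C7 hydroxyl exchanges with methanol on Ph2POCH3 (the sieves take up the methanol), the substrate-bound phosphinite binds rhodium, and hydride addition to the styrene then occurs inside a six-membered chelate (Rh, P, O, C7, C8, C8') that puts rhodium on C8' and hydrogen on C7', after which CO insertion and hydrogenolysis of the acyl give aldehyde 12 and free the catalyst. The closest known reaction type is the branched-selective hydroformylation of homoallylic alcohols steered by a catalytic, reversibly bound phosphinite, which delivers five-membered lactols. The lactol ring (O7, C7, C8, C8', C9') closes by 5-exo-trig addition of the C7 hydroxyl to the new formyl carbon. C8' is set by C8: in the chelate the C8 hydrogen eclipses the double bond (least allylic 1,3-strain), the C9 arm points away and rhodium arrives on the face of the tether, which should give the 8'R centre with the arylmethyl group trans to the C9 arm, while the anomeric carbon forms as a mixture that step 7 erases. The step needs formyl delivery to C8' against the benzylic preference of a styrene, and this is secured by the short tether (rhodium at C7' would need a seven-membered chelate), by the mild temperature at which undirected hydroformylation of a 1,2-disubstituted alkene is slow, and by the electron-rich aryl group, which weakens the benzylic bias. C8' also lies next to the carbonyl group in aldehyde 12 and in lactone 14, where the trans arrangement is the more stable one, so a minor epimer can be converged by base at the lactone stage.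

Step 7
Reactants: 13 (3R,4S,5S)-3-[3-(benzyloxy)-4-methoxybenzyl]-5-[3-(benzyloxy)-4-methoxyphenyl]-4-{[(tert-butyldimethylsilyl)oxy]methyl}tetrahydrofuran-2-ol
Product: 14 (3R,4S,5S)-3-[3-(benzyloxy)-4-methoxybenzyl]-5-[3-(benzyloxy)-4-methoxyphenyl]-4-{[(tert-butyldimethylsilyl)oxy]methyl}dihydrofuran-2(3H)-one
Conditions: TEMPO (10 mol%), PhI(OAc)2, CH2Cl2, rt
Reagents that add atoms: none
Why: Oxoammonium (TEMPO/PhI(OAc)2) oxidation of a lactol to the lactone under near-neutral conditions should merge both anomers and leave the silyl ether, the benzyl ethers and the three ring stereocentres alone.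

Step 8
Reactants: 14 (3R,4S,5S)-3-[3-(benzyloxy)-4-methoxybenzyl]-5-[3-(benzyloxy)-4-methoxyphenyl]-4-{[(tert-butyldimethylsilyl)oxy]methyl}dihydrofuran-2(3H)-one
Product: 15 (3R,4S,5S)-3-[3-(benzyloxy)-4-methoxybenzyl]-5-[3-(benzyloxy)-4-methoxyphenyl]-4-(hydroxymethyl)dihydrofuran-2(3H)-one
Conditions: HF·pyridine, pyridine, THF, 0 °C to rt
Reagents that add atoms: none
Why: Fluoride cleavage of a primary silyl ether, run in buffered and slightly acidic HF·pyridine because a basic fluoride source could move the lactone onto the freed C9 hydroxyl or epimerise C8'.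

Step 9
Reactants: 15 (3R,4S,5S)-3-[3-(benzyloxy)-4-methoxybenzyl]-5-[3-(benzyloxy)-4-methoxyphenyl]-4-(hydroxymethyl)dihydrofuran-2(3H)-one
Product: 16 [(2S,3S,4R)-4-[3-(benzyloxy)-4-methoxybenzyl]-2-[3-(benzyloxy)-4-methoxyphenyl]-5-oxotetrahydrofuran-3-yl]methyl methanesulfonate
Conditions: MsCl, Et3N, CH2Cl2, 0 °C
Reagents that add atoms: methanesulfonyl chloride, CS(=O)(=O)Cl
Why: Sulfonylation of the only free hydroxyl, a primary alcohol, by the sulfene formed from MsCl and Et3N.

Step 10
Reactants: 16 [(2S,3S,4R)-4-[3-(benzyloxy)-4-methoxybenzyl]-2-[3-(benzyloxy)-4-methoxyphenyl]-5-oxotetrahydrofuran-3-yl]methyl methanesulfonate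
Product: 18 (S)-[3-(benzyloxy)-4-methoxyphenyl]{(3S,4R)-4-[3-(benzyloxy)-4-methoxybenzyl]tetrahydrofuran-3-yl}methanol, via diol mesylate 17 (not isolated)
Conditions: LiBH4, THF, 0 °C to rt; then KOt-Bu, THF, 0 °C to rt
Reagents that add atoms: none
Why: Hydride reduction of the lactone frees the C7 and C9' oxygens, and on adding base the primary C9' alkoxide should displace the mesylate in an intramolecular Williamson etherification by 5-exo-tet closure, far faster than the 4-exo-tet oxetane closure open to the C7 alkoxide, with no stereocentre taking part.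

Step 11
Reactants: 18 (S)-[3-(benzyloxy)-4-methoxyphenyl]{(3S,4R)-4-[3-(benzyloxy)-4-methoxybenzyl]tetrahydrofuran-3-yl}methanol
Product: 19 5-[(S)-hydroxy{(3S,4R)-4-[(3-hydroxy-4-methoxyphenyl)methyl]tetrahydrofuran-3-yl}methyl]-2-methoxyphenol (CNP0108210.1)
Conditions: H2 (1 atm), Pd/C (10 wt%), EtOAc, rt
Reagents that add atoms: none
Why: Hydrogenolysis of the two aryl benzyl ethers over palladium on carbon in a neutral solvent, conditions under which the secondary benzylic C7 hydroxyl is expected to survive.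

Compound list
1 | tert-butyldimethyl(prop-2-yn-1-yloxy)silane | C#CCO[Si](C)(C)C(C)(C)C | starting material
2 | (Z)-tert-butyldimethyl{[3-(4,4,5,5-tetramethyl-1,3,2-dioxaborolan-2-yl)prop-2-en-1-yl]oxy}silane | CC1(C)OB(/C=C\CO[Si](C)(C)C(C)(C)C)OC1(C)C | intermediate
3 | lithium (chloromethyl)[(Z)-3-(tert-butyldimethylsilyloxy)prop-1-en-1-yl](pinacolato)borate | [Li+].ClC[B-]1(/C=C\CO[Si](C)(C)C(C)(C)C)OC(C)(C)C(C)(C)O1 | intermediate (not isolated)
4 | (Z)-tert-butyldimethyl{[4-(4,4,5,5-tetramethyl-1,3,2-dioxaborolan-2-yl)but-2-en-1-yl]oxy}silane | CC1(C)OB(C/C=C\CO[Si](C)(C)C(C)(C)C)OC1(C)C | intermediate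
5 | 3-(benzyloxy)-4-methoxybenzaldehyde | COc1ccc(C=O)cc1OCc1ccccc1 | starting material
6 | 2-{(1S,2S)-1-[3-(benzyloxy)-4-methoxyphenyl]-2-[(tert-butyldimethylsilyloxy)methyl]but-3-en-1-yloxy}-4,4,5,5-tetramethyl-1,3,2-dioxaborolane | C=C[C@@H](CO[Si](C)(C)C(C)(C)C)[C@H](OB1OC(C)(C)C(C)(C)O1)c1ccc(OC)c(OCc2ccccc2)c1 | intermediate (not isolated)
7 | (1S,2S)-1-[3-(benzyloxy)-4-methoxyphenyl]-2-{[(tert-butyldimethylsilyl)oxy]methyl}but-3-en-1-ol | C=C[C@@H](CO[Si](C)(C)C(C)(C)C)[C@H](O)c1ccc(OC)c(OCc2ccccc2)c1 | intermediate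
8 | 5-bromo-2-methoxyphenol | COc1ccc(Br)cc1O | starting material
9 | 2-(benzyloxy)-4-bromo-1-methoxybenzene | COc1ccc(Br)cc1OCc1ccccc1 | intermediate
10 | (1S,2S,3E)-1,4-bis[3-(benzyloxy)-4-methoxyphenyl]-2-{[(tert-butyldimethylsilyl)oxy]methyl}but-3-en-1-ol | COc1ccc(/C=C/[C@@H](CO[Si](C)(C)C(C)(C)C)[C@H](O)c2ccc(OC)c(OCc3ccccc3)c2)cc1OCc1ccccc1 | intermediate
11 | carbon monoxide | [C-]#[O+] | starting material
12 | (2R,3S,4S)-2-[3-(benzyloxy)-4-methoxybenzyl]-4-[3-(benzyloxy)-4-methoxyphenyl]-3-{[(tert-butyldimethylsilyl)oxy]methyl}-4-hydroxybutanal | O=C[C@H](Cc1ccc(OC)c(OCc2ccccc2)c1)[C@@H](CO[Si](C)(C)C(C)(C)C)[C@H](O)c1ccc(OC)c(OCc2ccccc2)c1 | intermediate (not isolated)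
13 | (3R,4S,5S)-3-[3-(benzyloxy)-4-methoxybenzyl]-5-[3-(benzyloxy)-4-methoxyphenyl]-4-{[(tert-butyldimethylsilyl)oxy]methyl}tetrahydrofuran-2-ol, both anomers at C2 | OC1[C@H](Cc2ccc(OC)c(OCc3ccccc3)c2)[C@@H](CO[Si](C)(C)C(C)(C)C)[C@@H](c2ccc(OC)c(OCc3ccccc3)c2)O1 | intermediate
14 | (3R,4S,5S)-3-[3-(benzyloxy)-4-methoxybenzyl]-5-[3-(benzyloxy)-4-methoxyphenyl]-4-{[(tert-butyldimethylsilyl)oxy]methyl}dihydrofuran-2(3H)-one | O=C1[C@H](Cc2ccc(OC)c(OCc3ccccc3)c2)[C@@H](CO[Si](C)(C)C(C)(C)C)[C@@H](c2ccc(OC)c(OCc3ccccc3)c2)O1 | intermediate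
15 | (3R,4S,5S)-3-[3-(benzyloxy)-4-methoxybenzyl]-5-[3-(benzyloxy)-4-methoxyphenyl]-4-(hydroxymethyl)dihydrofuran-2(3H)-one | O=C1[C@H](Cc2ccc(OC)c(OCc3ccccc3)c2)[C@@H](CO)[C@@H](c2ccc(OC)c(OCc3ccccc3)c2)O1 | intermediate
16 | [(2S,3S,4R)-4-[3-(benzyloxy)-4-methoxybenzyl]-2-[3-(benzyloxy)-4-methoxyphenyl]-5-oxotetrahydrofuran-3-yl]methyl methanesulfonate | O=C1[C@H](Cc2ccc(OC)c(OCc3ccccc3)c2)[C@@H](COS(C)(=O)=O)[C@@H](c2ccc(OC)c(OCc3ccccc3)c2)O1 | intermediate
17 | (2S,3R)-3-[3-(benzyloxy)-4-methoxybenzyl]-2-{(S)-[3-(benzyloxy)-4-methoxyphenyl](hydroxy)methyl}-4-hydroxybutyl methanesulfonate | OC[C@H](Cc1ccc(OC)c(OCc2ccccc2)c1)[C@@H](COS(C)(=O)=O)[C@H](O)c1ccc(OC)c(OCc2ccccc2)c1 | intermediate (not isolated)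
18 | (S)-[3-(benzyloxy)-4-methoxyphenyl]{(3S,4R)-4-[3-(benzyloxy)-4-methoxybenzyl]tetrahydrofuran-3-yl}methanol | COc1ccc(C[C@H]2COC[C@H]2[C@H](O)c2ccc(OC)c(OCc3ccccc3)c2)cc1OCc1ccccc1 | intermediate
19 | 5-[(S)-hydroxy{(3S,4R)-4-[(3-hydroxy-4-methoxyphenyl)methyl]tetrahydrofuran-3-yl}methyl]-2-methoxyphenol | COc1ccc(C[C@H]2COC[C@H]2[C@H](O)c2ccc(OC)c(O)c2)cc1O | target

Total step count: 11. Longest linear sequence: 10 steps (steps 1, 2, 3, 5, 6, 7, 8, 9, 10 and 11; step 4 is a side branch).

Steps most likely to fail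

Step 6 is the most exposed. The formyl group may be delivered to the benzylic carbon C7' instead of C8'. Exchange of the hindered secondary benzylic alcohol onto phosphorus may also be too slow to outrun undirected hydroformylation, hydrogenation of the styrene, or rearrangement of the benzylic phosphinite. A C8' epimer alone would not be fatal, since brief treatment of lactone 14 with DBU should converge it to the trans isomer. The fallback leaves carbon monoxide aside; it sets out from homoallylic alcohol 7 and comes back at lactone 14. Hydroboration–oxidation of the vinyl group (9-BBN, THF; then NaOH, H2O2) would give (1S,2S)-1-[3-(benzyloxy)-4-methoxyphenyl]-2-{[(tert-butyldimethylsilyl)oxy]methyl}butane-1,4-diol F1. Oxidative lactonisation of its primary alcohol (TEMPO, PhI(OAc)2, CH2Cl2) would give (4S,5S)-5-[3-(benzyloxy)-4-methoxyphenyl]-4-{[(tert-butyldimethylsilyl)oxy]methyl}dihydrofuran-2(3H)-one F2. Aldehyde 5 would be reduced (NaBH4, MeOH) to [3-(benzyloxy)-4-methoxyphenyl]methanol F3 and brominated (PBr3, Et2O, 0 °C) to 2-(benzyloxy)-4-(bromomethyl)-1-methoxybenzene F4. The lithium enolate of the lactone (LiN(SiMe3)2, THF, −78 °C) would then be alkylated with this bromide; the electrophile should enter trans to the C4 substituent, which gives 14.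

Step 5 comes next. Aryl transfer to the internal vinyl carbon, β-hydride elimination toward C8 that moves the double bond out of conjugation and on toward the carbinol, and oxidation of the benzylic alcohol by the arylpalladium species would all erode the yield of the E-styrene. The fallback replaces the Heck reaction by olefin metathesis; it sets out from 7 and aldehyde 5 and comes back at 10. Wittig methylenation of 5 (Ph3PCH3Br, KOt-Bu, THF) would give 2-(benzyloxy)-4-ethenyl-1-methoxybenzene F5. Cross-metathesis of this styrene with 7 (second-generation Hoveyda–Grubbs catalyst, RuCl2(SIMes)(=CH-C6H4-2-OiPr), CH2Cl2, 40 °C) should give the E-styrene 10 with loss of ethene.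

Step 10 is the third. After the first hydride transfer the lactolate oxygen may attack the mesylate and lock the molecule as a bridged acetal, hydride may displace the mesylate directly, or the C7 alkoxide may close an oxetane. The fallback separates reduction from activation; it sets out from lactone 14 and comes back at 18.
- Reduction (LiBH4, THF) would give (1S,2S,3R)-3-[3-(benzyloxy)-4-methoxybenzyl]-1-[3-(benzyloxy)-4-methoxyphenyl]-2-{[(tert-butyldimethylsilyl)oxy]methyl}butane-1,4-diol F6.
- Acetylation of both hydroxyls (Ac2O, pyridine, DMAP) would give (1S,2S,3R)-3-[3-(benzyloxy)-4-methoxybenzyl]-1-[3-(benzyloxy)-4-methoxyphenyl]-2-{[(tert-butyldimethylsilyl)oxy]methyl}butane-1,4-diyl diacetate F7.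
- Desilylation (HF·pyridine, THF) would give (1S,2S,3R)-3-[3-(benzyloxy)-4-methoxybenzyl]-1-[3-(benzyloxy)-4-methoxyphenyl]-2-(hydroxymethyl)butane-1,4-diyl diacetate F8.
- Mesylation (MsCl, Et3N, CH2Cl2, 0 °C) would give (1S,2S,3R)-3-[3-(benzyloxy)-4-methoxybenzyl]-1-[3-(benzyloxy)-4-methoxyphenyl]-2-[(methanesulfonyloxy)methyl]butane-1,4-diyl diacetate F9.
- Methanolysis of both acetates (K2CO3, MeOH, rt) frees the C9' alkoxide, which closes onto C9 by the same 5-exo-tet displacement and gives 18, with no hydride or lactolate present.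

Further compounds
F1 | step 6 | (1S,2S)-1-[3-(benzyloxy)-4-methoxyphenyl]-2-{[(tert-butyldimethylsilyl)oxy]methyl}butane-1,4-diol | OCC[C@@H](CO[Si](C)(C)C(C)(C)C)[C@H](O)c1ccc(OC)c(OCc2ccccc2)c1
F2 | step 6 | (4S,5S)-5-[3-(benzyloxy)-4-methoxyphenyl]-4-{[(tert-butyldimethylsilyl)oxy]methyl}dihydrofuran-2(3H)-one | O=C1C[C@@H](CO[Si](C)(C)C(C)(C)C)[C@@H](c2ccc(OC)c(OCc3ccccc3)c2)O1
F3 | step 6 | [3-(benzyloxy)-4-methoxyphenyl]methanol | COc1ccc(CO)cc1OCc1ccccc1
F4 | step 6 | 2-(benzyloxy)-4-(bromomethyl)-1-methoxybenzene | COc1ccc(CBr)cc1OCc1ccccc1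
F5 | step 5 | 2-(benzyloxy)-4-ethenyl-1-methoxybenzene | COc1ccc(C=C)cc1OCc1ccccc1
F6 | step 10 | (1S,2S,3R)-3-[3-(benzyloxy)-4-methoxybenzyl]-1-[3-(benzyloxy)-4-methoxyphenyl]-2-{[(tert-butyldimethylsilyl)oxy]methyl}butane-1,4-diol | OC[C@H](Cc1ccc(OC)c(OCc2ccccc2)c1)[C@@H](CO[Si](C)(C)C(C)(C)C)[C@H](O)c1ccc(OC)c(OCc2ccccc2)c1
F7 | step 10 | (1S,2S,3R)-3-[3-(benzyloxy)-4-methoxybenzyl]-1-[3-(benzyloxy)-4-methoxyphenyl]-2-{[(tert-butyldimethylsilyl)oxy]methyl}butane-1,4-diyl diacetate | CC(=O)OC[C@H](Cc1ccc(OC)c(OCc2ccccc2)c1)[C@@H](CO[Si](C)(C)C(C)(C)C)[C@H](OC(C)=O)c1ccc(OC)c(OCc2ccccc2)c1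
F8 | step 10 | (1S,2S,3R)-3-[3-(benzyloxy)-4-methoxybenzyl]-1-[3-(benzyloxy)-4-methoxyphenyl]-2-(hydroxymethyl)butane-1,4-diyl diacetate | CC(=O)OC[C@H](Cc1ccc(OC)c(OCc2ccccc2)c1)[C@@H](CO)[C@H](OC(C)=O)c1ccc(OC)c(OCc2ccccc2)c1
F9 | step 10 | (1S,2S,3R)-3-[3-(benzyloxy)-4-methoxybenzyl]-1-[3-(benzyloxy)-4-methoxyphenyl]-2-[(methanesulfonyloxy)methyl]butane-1,4-diyl diacetate | CC(=O)OC[C@H](Cc1ccc(OC)c(OCc2ccccc2)c1)[C@@H](COS(C)(=O)=O)[C@H](OC(C)=O)c1ccc(OC)c(OCc2ccccc2)c1
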